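## Analysis of the target

The target joins two ring systems through one CH2 group. The first is a 2,2-dimethyl-2H-chromene (benzene ring A fused to pyran ring B; O1, C2–C4, C4a, C5–C8, C8a) with hydroxyls at C5 and C7, a butanoyl group at C8 and the bridge at C6. The second is a cyclohexane-1,3,5-trione (ring C, C1′–C6′, drawn as a dienol) with the bridge at C6′, an acetyl group at C2′ and a quaternary C4′ bearing methyl and geranyl.

C4′ is the only stereocentre (R in the tautomer drawn). Its ring neighbours C3′ and C5′ are both enolised carbonyl carbons and differ only in what lies beyond them (acetyl-bearing C2′ or bridge-bearing C6′). No neighbouring group can direct its formation, so it must be set by desymmetrisation. The (2E) alkene of the geranyl chain is the second stereo-element.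

Sensitive groups are the two trisubstituted geranyl alkenes (cationic cyclisation under Brønsted or Lewis acid), the C3=C4 bond of ring B (acid, electrophiles, hydrogenation), the CH2 between two 1,3-dicarbonyl-type rings (retro-Michael cleavage) and the electron-rich phenol/enol array.

Ring A is fully substituted in a fixed order, with the pyran oxygen next to the butanoyl carbon. Once geranyl and ring B are present, a Lewis-acid acylation of ring A cannot be defended, so the butanoyl group has to be placed early and by a regiodefined method.

The strategy rests on reading ring C as a 2,2-disubstituted 3,5-dioxoheptanoate folded so that C6′ closes onto C5′. C4′ is then the central carbon of a 2-geranyl-2-methylmalonate whose two carboxyl carbons (later C3′ and C5′) are enantiotopic and can be distinguished by an esterase.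

## Retrosynthetic reasoning

**28 to 27.** The last operation only frees the C5 and C7 hydroxyls. They are carried as methoxymethyl ethers because these direct lithiation on ring A, survive strong base, and leave under mild acid methanolysis.

**27 to 25.** The C2′–acetyl bond is cut. C2′ is the only ring carbon of 25 that still carries hydrogen, so O-acylation followed by a 1,3 oxygen-to-carbon acyl shift can only end there.

**25 to 23 (key disconnection).** The C5′–C6′ bond is cut, which unfolds ring C into the open-chain 3,5-dioxo ester 23. C5′ becomes the ester carbon and C6′ the terminal carbon of the diketone dienolate, already carrying the chromenylmethyl group. The bridge is therefore never made by joining two finished rings. The quaternary carbon is untouched, so its configuration must be complete in 23.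

**23 to 22 to 9 + 20.** The 1,3-diketone is traced to a β-hydroxy ketone and then to an aldol union between the methyl ketone 9 and the aldehyde 20. The chain is cut between C4 and C5 because this makes the arene partner an aldehyde, which an enolate attacks much faster than the hindered butanoyl ketone. Cutting between C3 and C4 would need the arene partner as an enolate, in competition with its own butanoyl group.

**9 to 4.** The esterase hydrolyses one ester group of 3, and for the expected sense the free acid of 4 sits where the ring-closing ester (C5′) must be, while the surviving ester sits where the ketone (C3′) must be. Converting the acid directly into the ketone would give the mirror image of 9. So the surviving ester is reduced in the presence of the carboxylate (5), the acid is re-esterified (6), and the primary alcohol is taken through aldehyde 7 and carbinol 8 to ketone 9.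

**4 to 3 to 1 + 2.** The half-ester comes from the prochiral diester 3, made by alkylating 1 with 2. This is the only step that creates chirality.

**20 to 19 to 18.** The propanal side chain is a two-carbon extension of the C6 aldehyde of 18 by olefination and conjugate reduction of the enal. The chromene alkene rules out catalytic hydrogenation and the butanoyl ketone rules out metal hydrides.

**18 to 15.** The C8–butanoyl bond is cut on the protected chromene aldehyde. C8–H lies between an acetal ether and the ring oxygen, so it can be lithiated and acylated while the aldehyde is masked in the flask. This replaces an electrophilic acylation of the finished molecule, which the geranyl chain, ring B and the bridge would not survive.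

**15 to 14 to 12 to 10 + 11.** Ring B is formed by rearrangement of the aryl propargyl ether 12. Because 10 is symmetric, etherification at the hydroxyl para to the aldehyde and rearrangement to either ortho carbon give only 14, which fixes the substitution order of ring A.

## Alternatives that were turned down

**Alternative 1:** Ring A is cut at C7–C8 and grown last from a pyrone attached to the bridge. The precursor is the 4-hydroxy-6-(2-oxopentyl)pyran-2-one A2, which already carries the finished ring C on the CH2 at its C3. A magnesium alkoxide opens the lactone, the CH2 between the butanoyl carbonyl and the next ketone attacks the liberated ester carbonyl, and aromatisation gives the butanoylphloroglucinol A1.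

- For: the butanoyl group is built into ring A, so no aromatic acylation is needed. On this point it is stronger than the chosen route, which spends a lithiation step. Aromatisation also drives the closure.
- Against: the key step runs on a CH2-bridged pair of 1,3-dicarbonyl units under alkoxide, where retro-Michael cleavage of the bridge threatens. Ring B must then be annulated onto A1 with 3-methylbut-2-enal A3. The free CH of A1 lies between two hydroxyls, and only reaction through the one next to the butanoyl carbon gives the target, so a mixture of regioisomers is expected. The stereocentre still has to be made separately.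
- In its place the chosen strategy fixes the ring A pattern by symmetry at the start and closes ring C on a protected, non-bridged chain.

**Alternative 2:** Ring B is cut at C8a–O1, C4a–C4 and O1–C2. Fluoride releases an aryne from the silylaryl triflate A5. The carbonyl oxygen of A3 adds at the aryne carbon remote from the flanking acetal ether, the aryl anion closes a benzoxete, and ring opening to an ortho-quinone methide followed by 6π closure gives the chromene A4.

- For: the orientation of ring B follows from the aryne polarisation, and three bonds form in one step. A4 has two lithiation sites of graded acidity (C6 between two acetal ethers, then C8), so both substituents could be introduced without masking an aldehyde. On that point it is stronger.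
- Against: it spends its key step on the ring that is easiest to make; the chosen route gets ring B regiospecifically in two steps. A5 needs several steps from a phloroglucinol derivative. Neither ring C nor the stereocentre is addressed, so that part would be done as in the chosen route anyway, and the total is longer.

**Alternative 3:** Ring C is cut at C2′–C3′. The precursor is the 6-acetonylpyran-2,4-dione A7. A magnesium alkoxide opens the lactone, and the acetonyl CH2, now between two ketones, attacks the released ester carbonyl to give the acetylated trione A6. A6 would then be joined to aldehyde 18 by reductive alkylation.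

- For: the acetyl group arrives with the ring closure and the nucleophile is a doubly activated CH2, so mild equilibrating conditions suffice. With the expected sense of hydrolysis, the free acid of 4 could become the ketone carbon directly, so ring C is reached in clearly fewer steps. On step economy it is stronger.
- Against: the ring-opened 2,2-disubstituted β-keto ester meets a nucleophilic alkoxide under equilibrating conditions, which favours retro-Claisen cleavage at the ketone next to the quaternary carbon. The bridge must be formed last in a bimolecular condensation between a doubly ortho-substituted aldehyde and the trione, where double addition and bridge scrambling are likely.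
- In its place the chosen strategy carries the bridge carbon in the chain and closes the ring with a non-nucleophilic base under kinetic control. The chemistry of this alternative is kept as the fallback for the key step.

Key step: step 16

Assumption on the chemistry: pig liver esterase is taken to hydrolyse the pro-S ester group of 3, the sense expected for 2-methylmalonates with a large lipophilic second substituent, giving the (R)-half-ester 4; steps 3 to 7 are laid out for this sense.

## Route

Step 1
Reactants: 1 dimethyl 2-methylpropanedioate; 2 geranyl bromide, (2E)-1-bromo-3,7-dimethylocta-2,6-diene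
Product: 3 dimethyl 2-[(2E)-3,7-dimethylocta-2,6-dien-1-yl]-2-methylpropanedioate
Conditions: NaH, THF, 0 °C; then 2, 0 °C → rt
Reagents that add atoms: none
Why: Malonate alkylation; the sodium enolate displaces the primary allylic bromide by SN2, and the product has no acidic hydrogen, so it cannot react again.

Step 2
Reactants: 3 dimethyl 2-[(2E)-3,7-dimethylocta-2,6-dien-1-yl]-2-methylpropanedioate
Product: 4 (2R)-2-[(2E)-3,7-dimethylocta-2,6-dien-1-yl]-3-methoxy-2-methyl-3-oxopropanoic acid
Conditions: pig liver esterase, phosphate buffer pH 7.5, DMSO (10% v/v), rt, pH-stat (1 M NaOH); then HCl to pH 3, 0 °C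
Reagents that add atoms: water, O
Why: Enzymatic desymmetrisation of a prochiral diester; the active site places geranyl in the large hydrophobic pocket and methyl in the small one, so one enantiotopic ester group reaches the serine and the stereocentre is set by the enzyme; the half-ester is not hydrolysed further because the carboxylate is a poor substrate.

Step 3
Reactants: 4 (2R)-2-[(2E)-3,7-dimethylocta-2,6-dien-1-yl]-3-methoxy-2-methyl-3-oxopropanoic acid
Product: 5 (2S,4E)-2-(hydroxymethyl)-2,5,9-trimethyldeca-4,8-dienoic acid
Conditions: LiBH4 (3 equiv, the first taken up by the acid proton), THF, 0 → 45 °C; then 1 M HCl, 0 °C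
Reagents that add atoms: none
Why: Chemoselective borohydride reduction; the carboxylate is inert to LiBH4 while the methyl ester is reduced to the primary alcohol, and the alkenes and the quaternary centre are untouched (the descriptor changes by priority only).

Step 4
Reactants: 5 (2S,4E)-2-(hydroxymethyl)-2,5,9-trimethyldeca-4,8-dienoic acid
Product: 6 methyl (2S,4E)-2-(hydroxymethyl)-2,5,9-trimethyldeca-4,8-dienoate
Conditions: MeI, KHCO3, DMF, rt
Reagents that add atoms: iodomethane, CI
Why: O-alkylation of the carboxylate by SN2; the neutral primary alcohol is not alkylated under bicarbonate, and a β-lactone cannot form under these conditions.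

Step 5
Reactants: 6 methyl (2S,4E)-2-(hydroxymethyl)-2,5,9-trimethyldeca-4,8-dienoate
Product: 7 methyl (2S,4E)-2-formyl-2,5,9-trimethyldeca-4,8-dienoate
Conditions: Dess–Martin periodinane, NaHCO3, CH2Cl2, 0 °C → rt
Reagents that add atoms: none
Why: Dess–Martin oxidation of a neopentyl-type primary alcohol; the aldehyde has no α-hydrogen, so it cannot epimerise or enolise, and the buffer protects the geranyl alkenes from acid.

Step 6
Reactants: 7 methyl (2S,4E)-2-formyl-2,5,9-trimethyldeca-4,8-dienoate
Product: 8 methyl (2S,4E)-2-(1-hydroxyethyl)-2,5,9-trimethyldeca-4,8-dienoate, both epimers at the carbinol carbon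
Conditions: CH3MgBr, THF, −78 °C; aq. NH4Cl
Reagents that add atoms: methylmagnesium bromide, C[Mg]Br
Why: Grignard addition; the aldehyde reacts far faster at −78 °C than the hindered ester on the quaternary carbon, and the new carbinol centre need not be controlled because it is oxidised in the next step.

Step 7
Reactants: 8 methyl (2S,4E)-2-(1-hydroxyethyl)-2,5,9-trimethyldeca-4,8-dienoate
Product: 9 methyl (2S,4E)-2-acetyl-2,5,9-trimethyldeca-4,8-dienoate
Conditions: Dess–Martin periodinane, NaHCO3, CH2Cl2, 0 °C → rt
Reagents that add atoms: none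
Why: Dess–Martin oxidation of the secondary alcohol; the resulting β-keto ester is blocked at the α-carbon and configurationally stable, with the ketone at the former ester carbon and the ester at the former acid carbon, as ring C requires.

Step 8
Reactants: 10 2,4,6-trihydroxybenzaldehyde; 11 3-chloro-3-methylbut-1-yne
Product: 12 2,6-dihydroxy-4-[(2-methylbut-3-yn-2-yl)oxy]benzaldehyde
Conditions: K2CO3 (1.1 equiv), KI, CuI (cat.), acetone, 50 °C
Reagents that add atoms: none
Why: Copper-assisted O-propargylation of a phenol; the hydroxyl para to the aldehyde is the most acidic and the only one not hydrogen-bonded to the carbonyl, so one equivalent of base directs etherification there.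

Step 9
Reactants: 12 2,6-dihydroxy-4-[(2-methylbut-3-yn-2-yl)oxy]benzaldehyde
Product: 14 5,7-dihydroxy-2,2-dimethyl-2H-chromene-6-carbaldehyde, via allenyl phenol 13 (not isolated)
Conditions: o-xylene, 140 °C
Reagents that add atoms: none
Why: Aromatic propargyl Claisen rearrangement to the ortho-allenyl phenol, then 1,5-hydrogen shift and oxa-6π electrocyclisation; the two ortho carbons are equivalent by symmetry, so only one chromene can form, with the aldehyde at C6 between the two hydroxyls.

Step 10
Reactants: 14 5,7-dihydroxy-2,2-dimethyl-2H-chromene-6-carbaldehyde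
Product: 15 5,7-bis(methoxymethoxy)-2,2-dimethyl-2H-chromene-6-carbaldehyde
Conditions: NaH (2.4 equiv), MOMCl (2.6 equiv), DMF, 0 °C → rt
Reagents that add atoms: chloromethyl methyl ether, COCCl
Why: Williamson-type acetal ether formation; full deprotonation with NaH overcomes the hydrogen bonds of both hydroxyls to the aldehyde, and the hard electrophile reacts at oxygen.

Step 11
Reactants: 15 5,7-bis(methoxymethoxy)-2,2-dimethyl-2H-chromene-6-carbaldehyde
Product: 18 8-butanoyl-5,7-bis(methoxymethoxy)-2,2-dimethyl-2H-chromene-6-carbaldehyde, via lithium aminoalkoxide 16 (not isolated), via 8-lithio aminoalkoxide 17 (not isolated)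
Conditions: 1-methylpiperazine, n-BuLi, THF, −20 °C; 15; n-BuLi (3 equiv), TMEDA, −20 → 0 °C; PrCON(OMe)Me (excess), −78 → 0 °C; aq. NH4Cl
Reagents that add atoms: N-methoxy-N-methylbutanamide, CCCC(=O)N(C)OC
Why: In situ protection of an aromatic aldehyde as its α-amino alkoxide followed by directed ortho-metalation; both positions next to the masked aldehyde are blocked, so butyllithium removes the only ring hydrogen, C8–H between an acetal ether and the pyran oxygen, and the N-methoxy-N-methylamide delivers the ketone without over-addition; work-up releases aldehyde and ketone together.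

Step 12
Reactants: 18 8-butanoyl-5,7-bis(methoxymethoxy)-2,2-dimethyl-2H-chromene-6-carbaldehyde
Product: 19 (2E)-3-[8-butanoyl-5,7-bis(methoxymethoxy)-2,2-dimethyl-2H-chromen-6-yl]prop-2-enal
Conditions: Ph3P=CHCHO (1.2 equiv), toluene, 90 °C
Reagents that add atoms: (triphenylphosphoranylidene)acetaldehyde, O=CC=P(c1ccccc1)(c1ccccc1)c1ccccc1
Why: Wittig olefination with a stabilised ylide, which gives the E-enal and reacts with the aldehyde but not with the doubly ortho-substituted aryl ketone.

Step 13
Reactants: 19 (2E)-3-[8-butanoyl-5,7-bis(methoxymethoxy)-2,2-dimethyl-2H-chromen-6-yl]prop-2-enal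
Product: 20 3-[8-butanoyl-5,7-bis(methoxymethoxy)-2,2-dimethyl-2H-chromen-6-yl]propanal
Conditions: Hantzsch ester (1.1 equiv), dibenzylammonium trifluoroacetate (10 mol %), THF, rt
Reagents that add atoms: none
Why: Iminium-catalysed transfer hydrogenation of an enal; hydride is delivered only to the β-carbon of the iminium ion, so the chromene alkene, the aryl ketone and the acetal ethers are left alone.

Step 14
Reactants: 9 methyl (2S,4E)-2-acetyl-2,5,9-trimethyldeca-4,8-dienoate; 20 3-[8-butanoyl-5,7-bis(methoxymethoxy)-2,2-dimethyl-2H-chromen-6-yl]propanal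
Product: 22 methyl (2S)-7-[8-butanoyl-5,7-bis(methoxymethoxy)-2,2-dimethyl-2H-chromen-6-yl]-2-[(2E)-3,7-dimethylocta-2,6-dien-1-yl]-5-hydroxy-2-methyl-3-oxoheptanoate, both C5 epimers, via lithium enolate 21 (not isolated)
Conditions: 9, LiN(iPr)2 (1.05 equiv), THF, −78 °C; 20, −78 °C; AcOH, −78 °C
Reagents that add atoms: none
Why: Directed aldol addition; 9 can enolise only at its methyl group, and the enolate adds to the aldehyde at −78 °C much faster than it attacks or deprotonates the shielded butanoyl ketone; the cold quench prevents retro-aldol and lactonisation onto the ester, and the carbinol centre is oxidised in step 15.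

Step 15
Reactants: 22 methyl (2S)-7-[8-butanoyl-5,7-bis(methoxymethoxy)-2,2-dimethyl-2H-chromen-6-yl]-2-[(2E)-3,7-dimethylocta-2,6-dien-1-yl]-5-hydroxy-2-methyl-3-oxoheptanoate
Product: 23 methyl (2S)-7-[8-butanoyl-5,7-bis(methoxymethoxy)-2,2-dimethyl-2H-chromen-6-yl]-2-[(2E)-3,7-dimethylocta-2,6-dien-1-yl]-2-methyl-3,5-dioxoheptanoate
Conditions: Dess–Martin periodinane, NaHCO3, CH2Cl2, 0 °C → rt
Reagents that add atoms: none
Why: Dess–Martin oxidation of a β-hydroxy ketone to the 1,3-diketone under buffered, non-basic conditions, which avoids retro-aldol and spares the alkenes and acetal ethers.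

Step 16
Reactants: 23 methyl (2S)-7-[8-butanoyl-5,7-bis(methoxymethoxy)-2,2-dimethyl-2H-chromen-6-yl]-2-[(2E)-3,7-dimethylocta-2,6-dien-1-yl]-2-methyl-3,5-dioxoheptanoate
Product: 25 2-{[8-butanoyl-5,7-bis(methoxymethoxy)-2,2-dimethyl-2H-chromen-6-yl]methyl}-4-[(2E)-3,7-dimethylocta-2,6-dien-1-yl]-3,5-dihydroxy-4-methylcyclohexa-2,5-dien-1-one (S at C4 in the tautomer drawn), via trilithium dienolate 24 (not isolated)
Conditions: LiN(iPr)2 (3.5 equiv), THF, −78 → 0 °C; then 1 M HCl to pH 3, 0 °C
Reagents that add atoms: none
Why: The amide base first removes the hydrogen at C4 between the two ketones and an α-hydrogen of the butanoyl group, and a third equivalent removes C6–H to give the dienolate 24. C6, the carbon carrying the chromenylmethyl group, then adds to the methyl ester carbonyl on the quaternary carbon and methoxide leaves; this is an intramolecular Claisen (Dieckmann-type) condensation, the known base-mediated cyclisation of 2,2-disubstituted 3,5-dioxoalkanoates to cyclohexane-1,3,5-triones. Ring C closes by forming C5′–C6′ in the 6-(enolendo)-exo-trig mode, which is favoured. The new ring is deprotonated at once at C6′, now between two carbonyls, which makes the closure irreversible. No stereocentre is formed; the quaternary carbon has no hydrogen and none of its bonds breaks, so the enzyme-set configuration is carried through. The selectivity needed is closure over retro-Claisen cleavage at the ketone beside the quaternary carbon, and it is secured by the non-nucleophilic base, the low temperature and the fact that methoxide appears only after the ring has formed. The other carbanionic sites cannot compete: C4 could only close a four-membered ring, and the butanoyl enolate would need a ring of twelve or more atoms. The ester keeps its full electrophilicity because the quaternary carbon insulates it from the enolate system.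

Step 17
Reactants: 25 2-{[8-butanoyl-5,7-bis(methoxymethoxy)-2,2-dimethyl-2H-chromen-6-yl]methyl}-4-[(2E)-3,7-dimethylocta-2,6-dien-1-yl]-3,5-dihydroxy-4-methylcyclohexa-2,5-dien-1-one
Product: 27 2-acetyl-6-{[8-butanoyl-5,7-bis(methoxymethoxy)-2,2-dimethyl-2H-chromen-6-yl]methyl}-4-[(2E)-3,7-dimethylocta-2,6-dien-1-yl]-3,5-dihydroxy-4-methylcyclohexa-2,5-dien-1-one (R at C4 in the tautomer drawn, same spatial arrangement), via enol acetate 26 (not isolated)
Conditions: Ac2O (1.2 equiv), Et3N, DMAP (0.5 equiv), CH2Cl2, 0 °C → rt
Reagents that add atoms: acetic anhydride, CC(=O)OC(C)=O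
Why: O-acylation of the enolised trione followed by DMAP-mediated oxygen-to-carbon acyl transfer (Steglich-type rearrangement of an enol ester, as in the preparation of 2-acylcyclohexane-1,3-diones); acyl transfer is reversible, and the only product that is a stabilised enolised tricarbonyl is the one acetylated at the single ring CH.

Step 18
Reactants: 27 2-acetyl-6-{[8-butanoyl-5,7-bis(methoxymethoxy)-2,2-dimethyl-2H-chromen-6-yl]methyl}-4-[(2E)-3,7-dimethylocta-2,6-dien-1-yl]-3,5-dihydroxy-4-methylcyclohexa-2,5-dien-1-one
Product: 28 2-acetyl-6-[(8-butanoyl-5,7-dihydroxy-2,2-dimethyl-2H-chromen-6-yl)methyl]-4-[(2E)-3,7-dimethylocta-2,6-dien-1-yl]-3,5-dihydroxy-4-methylcyclohexa-2,5-dien-1-one (CNP0152509.1)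
Conditions: 3 M aq. HCl, MeOH, 40 °C
Reagents that add atoms: none
Why: Acid-catalysed methanolysis of aryl methoxymethyl ethers; the ether at C7 is assisted by chelation to the butanoyl carbonyl, and dilute acid in methanol at this temperature is below what is needed to protonate the trisubstituted alkenes or the chromene double bond.

## Compound list

1 | dimethyl 2-methylpropanedioate | COC(=O)C(C)C(=O)OC | starting material
2 | geranyl bromide | BrC/C=C(\C)CCC=C(C)C | starting material
3 | dimethyl 2-[(2E)-3,7-dimethylocta-2,6-dien-1-yl]-2-methylpropanedioate | COC(=O)C(C)(C/C=C(\C)CCC=C(C)C)C(=O)OC | intermediate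
4 | (2R)-2-[(2E)-3,7-dimethylocta-2,6-dien-1-yl]-3-methoxy-2-methyl-3-oxopropanoic acid | OC(=O)[C@@](C)(C/C=C(\C)CCC=C(C)C)C(=O)OC | intermediate
5 | (2S,4E)-2-(hydroxymethyl)-2,5,9-trimethyldeca-4,8-dienoic acid | OC(=O)[C@@](C)(C/C=C(\C)CCC=C(C)C)CO | intermediate
6 | methyl (2S,4E)-2-(hydroxymethyl)-2,5,9-trimethyldeca-4,8-dienoate | COC(=O)[C@@](C)(C/C=C(\C)CCC=C(C)C)CO | intermediate
7 | methyl (2S,4E)-2-formyl-2,5,9-trimethyldeca-4,8-dienoate | COC(=O)[C@@](C)(C/C=C(\C)CCC=C(C)C)C=O | intermediate
8 | methyl (2S,4E)-2-(1-hydroxyethyl)-2,5,9-trimethyldeca-4,8-dienoate, carbinol epimers | COC(=O)[C@@](C)(C/C=C(\C)CCC=C(C)C)C(C)O | intermediate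
9 | methyl (2S,4E)-2-acetyl-2,5,9-trimethyldeca-4,8-dienoate | COC(=O)[C@@](C)(C/C=C(\C)CCC=C(C)C)C(C)=O | intermediate
10 | 2,4,6-trihydroxybenzaldehyde | O=Cc1c(O)cc(O)cc1O | starting material
11 | 3-chloro-3-methylbut-1-yne | CC(C)(Cl)C#C | starting material
12 | 2,6-dihydroxy-4-[(2-methylbut-3-yn-2-yl)oxy]benzaldehyde | O=Cc1c(O)cc(OC(C)(C)C#C)cc1O | intermediate
13 | 2,4,6-trihydroxy-3-(3-methylbuta-1,2-dien-1-yl)benzaldehyde | O=Cc1c(O)cc(O)c(C=C=C(C)C)c1O | intermediate
14 | 5,7-dihydroxy-2,2-dimethyl-2H-chromene-6-carbaldehyde | O=Cc1c(O)cc2OC(C)(C)C=Cc2c1O | intermediate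
15 | 5,7-bis(methoxymethoxy)-2,2-dimethyl-2H-chromene-6-carbaldehyde | O=Cc1c(OCOC)cc2OC(C)(C)C=Cc2c1OCOC | intermediate
16 | lithium [5,7-bis(methoxymethoxy)-2,2-dimethyl-2H-chromen-6-yl](4-methylpiperazin-1-yl)methanolate | CN1CCN(CC1)C(O[Li])c1c(OCOC)cc2OC(C)(C)C=Cc2c1OCOC | intermediate
17 | 8-lithio derivative of 16 | CN1CCN(CC1)C(O[Li])c1c(OCOC)c([Li])c2OC(C)(C)C=Cc2c1OCOC | intermediate
18 | 8-butanoyl-5,7-bis(methoxymethoxy)-2,2-dimethyl-2H-chromene-6-carbaldehyde | CCCC(=O)c1c(OCOC)c(C=O)c(OCOC)c2C=CC(C)(C)Oc12 | intermediate
19 | (2E)-3-[8-butanoyl-5,7-bis(methoxymethoxy)-2,2-dimethyl-2H-chromen-6-yl]prop-2-enal | CCCC(=O)c1c(OCOC)c(/C=C/C=O)c(OCOC)c2C=CC(C)(C)Oc12 | intermediate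
20 | 3-[8-butanoyl-5,7-bis(methoxymethoxy)-2,2-dimethyl-2H-chromen-6-yl]propanal | CCCC(=O)c1c(OCOC)c(CCC=O)c(OCOC)c2C=CC(C)(C)Oc12 | intermediate
21 | lithium enolate of 9 | COC(=O)[C@@](C)(C/C=C(\C)CCC=C(C)C)C(=C)O[Li] | intermediate
22 | methyl (2S)-7-[8-butanoyl-5,7-bis(methoxymethoxy)-2,2-dimethyl-2H-chromen-6-yl]-2-[(2E)-3,7-dimethylocta-2,6-dien-1-yl]-5-hydroxy-2-methyl-3-oxoheptanoate, C5 epimers | COC(=O)[C@@](C)(C/C=C(\C)CCC=C(C)C)C(=O)CC(O)CCc1c(OCOC)c(C(=O)CCC)c2OC(C)(C)C=Cc2c1OCOC | intermediate
23 | methyl (2S)-7-[8-butanoyl-5,7-bis(methoxymethoxy)-2,2-dimethyl-2H-chromen-6-yl]-2-[(2E)-3,7-dimethylocta-2,6-dien-1-yl]-2-methyl-3,5-dioxoheptanoate | COC(=O)[C@@](C)(C/C=C(\C)CCC=C(C)C)C(=O)CC(=O)CCc1c(OCOC)c(C(=O)CCC)c2OC(C)(C)C=Cc2c1OCOC | intermediate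
24 | trilithium salt of 23 (diketone dienolate plus butanoyl enolate) | COC(=O)[C@@](C)(C/C=C(\C)CCC=C(C)C)C(O[Li])=CC(O[Li])=CCc1c(OCOC)c(C(O[Li])=CCC)c2OC(C)(C)C=Cc2c1OCOC | intermediate
25 | 2-{[8-butanoyl-5,7-bis(methoxymethoxy)-2,2-dimethyl-2H-chromen-6-yl]methyl}-4-[(2E)-3,7-dimethylocta-2,6-dien-1-yl]-3,5-dihydroxy-4-methylcyclohexa-2,5-dien-1-one | CCCC(=O)c1c(OCOC)c(CC2=C(O)[C@@](C)(C/C=C(\C)CCC=C(C)C)C(O)=CC2=O)c(OCOC)c2C=CC(C)(C)Oc12 | intermediate
26 | 5-O-acetyl enol ester of 25 | CCCC(=O)c1c(OCOC)c(CC2=C(O)[C@@](C)(C/C=C(\C)CCC=C(C)C)C(OC(C)=O)=CC2=O)c(OCOC)c2C=CC(C)(C)Oc12 | intermediate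
27 | 2-acetyl-6-{[8-butanoyl-5,7-bis(methoxymethoxy)-2,2-dimethyl-2H-chromen-6-yl]methyl}-4-[(2E)-3,7-dimethylocta-2,6-dien-1-yl]-3,5-dihydroxy-4-methylcyclohexa-2,5-dien-1-one | CCCC(=O)c1c(OCOC)c(CC2=C(O)[C@@](C)(C/C=C(\C)CCC=C(C)C)C(O)=C(C(C)=O)C2=O)c(OCOC)c2C=CC(C)(C)Oc12 | intermediate
28 | 2-acetyl-6-[(8-butanoyl-5,7-dihydroxy-2,2-dimethyl-2H-chromen-6-yl)methyl]-4-[(2E)-3,7-dimethylocta-2,6-dien-1-yl]-3,5-dihydroxy-4-methylcyclohexa-2,5-dien-1-one | CCCC(=O)c1c(O)c(CC2=C(O)[C@@](C)(C/C=C(\C)CCC=C(C)C)C(O)=C(C(C)=O)C2=O)c(O)c2c1OC(C)(C)C=C2 | target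

## Step count and risk

Total step count: 18. Longest linear sequence: 12 steps (steps 1–7, then 14–18). The arene branch (steps 8–13) joins at step 14.

**Step 16 (key step).** The most likely failure is retro-Claisen cleavage at the ketone beside the quaternary carbon. The second is incomplete formation of the C6 carbanion, because the diketonate and the butanoyl enolate take up base first, which would leave intermolecular condensation as the main path. The fallback closes ring C at its other flank with the acetyl group already in the chain. It sets out from 4 and uses 18. Acid 4 is converted with carbonyldiimidazole into methyl (2R,4E)-2-(1H-imidazole-1-carbonyl)-2,5,9-trimethyldeca-4,8-dienoate F1. F1 acylates the terminal carbon of the dianion of pentane-2,4-dione to give methyl (2R)-2-[(2E)-3,7-dimethylocta-2,6-dien-1-yl]-2-methyl-3,5,7-trioxooctanoate F2. Mg(OMe)2 in methanol then closes F2 through its doubly activated CH2 to (4R)-2-acetyl-4-[(2E)-3,7-dimethylocta-2,6-dien-1-yl]-3,5-dihydroxy-4-methylcyclohexa-2,5-dien-1-one F3. Here the acid carbon of 4 becomes the ketone directly, which is the correct sense for this closure. Reductive alkylation of F3 with aldehyde 18 (Hantzsch ester, L-proline) forms the bridge and comes back to the route at 27.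

**Step 2.** Discrimination between the enantiotopic ester groups may be incomplete, or hydrolysis may proceed with the opposite sense for this branched allylic substituent. If the opposite half-ester forms, the route sets out from 3 through (2S)-2-[(2E)-3,7-dimethylocta-2,6-dien-1-yl]-3-methoxy-2-methyl-3-oxopropanoic acid F4. Oxalyl chloride gives methyl (2R,4E)-2-(chlorocarbonyl)-2,5,9-trimethyldeca-4,8-dienoate F5, and LiCu(CH3)2 at −78 °C converts the acid chloride into the methyl ketone. This comes back at 9 and replaces steps 3–7.

**Step 11.** Masking of the hindered aldehyde may be incomplete, so butyllithium adds to it, or metalation may occur at the vinylic C4–H instead of C8–H. The fallback isolates a protected aldehyde. From 15, trimethyl orthoformate and pyridinium p-toluenesulfonate in methanol give 6-(dimethoxymethyl)-5,7-bis(methoxymethoxy)-2,2-dimethyl-2H-chromene F6. Lithiation with n-BuLi/TMEDA and acylation with N-methoxy-N-methylbutanamide give 1-[6-(dimethoxymethyl)-5,7-bis(methoxymethoxy)-2,2-dimethyl-2H-chromen-8-yl]butan-1-one F7. Mild hydrolysis (pyridinium p-toluenesulfonate, wet acetone) comes back at 18.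

**Step 12.** Olefination of the doubly ortho-substituted aldehyde may be slow, and the less hindered enal product may be homologated a second time. The fallback leaves olefination. From 18, reductive Knoevenagel alkylation of Meldrum's acid (Hantzsch ester, L-proline, ethanol) gives 5-{[8-butanoyl-5,7-bis(methoxymethoxy)-2,2-dimethyl-2H-chromen-6-yl]methyl}-2,2-dimethyl-1,3-dioxane-4,6-dione F8. Amine-catalysed hydrosilylation (PhSiH3, Et3N, then water) converts F8 into the propanal with loss of acetone and carbon dioxide. This comes back at 20 and also replaces step 13.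

**Step 18.** Acid may trigger addition of an enol oxygen to the geranyl alkene or hydration of the chromene double bond before both acetal ethers are cleaved. The fallback avoids protic acid. From 27, trimethylsilyl triflate buffered with 2,2′-bipyridyl in acetonitrile exchanges the methoxymethyl groups for silyl groups, giving the tetrakis(trimethylsilyl) derivative F9 (silylated at O5, O7 and both enol oxygens). Water then hydrolyses F9 and comes back at 28.

## Further compounds

F1 | step 16 | methyl (2R,4E)-2-(1H-imidazole-1-carbonyl)-2,5,9-trimethyldeca-4,8-dienoate | O=C(n1ccnc1)[C@@](C)(C/C=C(\C)CCC=C(C)C)C(=O)OC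
F2 | step 16 | methyl (2R)-2-[(2E)-3,7-dimethylocta-2,6-dien-1-yl]-2-methyl-3,5,7-trioxooctanoate | CC(=O)CC(=O)CC(=O)[C@@](C)(C/C=C(\C)CCC=C(C)C)C(=O)OC
F3 | step 16 | (4R)-2-acetyl-4-[(2E)-3,7-dimethylocta-2,6-dien-1-yl]-3,5-dihydroxy-4-methylcyclohexa-2,5-dien-1-one | C1=C(O)[C@@](C)(C/C=C(\C)CCC=C(C)C)C(O)=C(C(C)=O)C1=O
F4 | step 2 | (2S)-2-[(2E)-3,7-dimethylocta-2,6-dien-1-yl]-3-methoxy-2-methyl-3-oxopropanoic acid | OC(=O)[C@](C)(C/C=C(\C)CCC=C(C)C)C(=O)OC
F5 | step 2 | methyl (2R,4E)-2-(chlorocarbonyl)-2,5,9-trimethyldeca-4,8-dienoate | ClC(=O)[C@](C)(C/C=C(\C)CCC=C(C)C)C(=O)OC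
F6 | step 11 | 6-(dimethoxymethyl)-5,7-bis(methoxymethoxy)-2,2-dimethyl-2H-chromene | COC(OC)c1c(OCOC)cc2OC(C)(C)C=Cc2c1OCOC
F7 | step 11 | 1-[6-(dimethoxymethyl)-5,7-bis(methoxymethoxy)-2,2-dimethyl-2H-chromen-8-yl]butan-1-one | CCCC(=O)c1c(OCOC)c(C(OC)OC)c(OCOC)c2C=CC(C)(C)Oc12
F8 | step 12 | 5-{[8-butanoyl-5,7-bis(methoxymethoxy)-2,2-dimethyl-2H-chromen-6-yl]methyl}-2,2-dimethyl-1,3-dioxane-4,6-dione | CCCC(=O)c1c(OCOC)c(CC2C(=O)OC(C)(C)OC2=O)c(OCOC)c2C=CC(C)(C)Oc12
F9 | step 18 | tetrakis(trimethylsilyl) derivative of 28 (O5, O7 and both enol oxygens) | CCCC(=O)c1c(O[Si](C)(C)C)c(CC2=C(O[Si](C)(C)C)[C@@](C)(C/C=C(\C)CCC=C(C)C)C(O[Si](C)(C)C)=C(C(C)=O)C2=O)c(O[Si](C)(C)C)c2C=CC(C)(C)Oc12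
A1 | alternative 1 | 2-acetyl-6-[(3-butanoyl-2,4,6-trihydroxyphenyl)methyl]-4-[(2E)-3,7-dimethylocta-2,6-dien-1-yl]-3,5-dihydroxy-4-methylcyclohexa-2,5-dien-1-one | CCCC(=O)c1c(O)c(CC2=C(O)[C@@](C)(C/C=C(\C)CCC=C(C)C)C(O)=C(C(C)=O)C2=O)c(O)cc1O
A2 | alternative 1 | 3-{[3-acetyl-5-[(2E)-3,7-dimethylocta-2,6-dien-1-yl]-2,6-dihydroxy-5-methyl-4-oxocyclohexa-2,6-dien-1-yl]methyl}-4-hydroxy-6-(2-oxopentyl)-2H-pyran-2-one | CCCC(=O)CC1=CC(O)=C(CC2=C(O)[C@@](C)(C/C=C(\C)CCC=C(C)C)C(O)=C(C(C)=O)C2=O)C(=O)O1
A3 | alternative 1 | 3-methylbut-2-enal | CC(C)=CC=O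
A4 | alternative 2 | 5,7-bis(methoxymethoxy)-2,2-dimethyl-2H-chromene | CC1(C)C=Cc2c(OCOC)cc(OCOC)cc2O1
A5 | alternative 2 | 3,5-bis(methoxymethoxy)-2-(trimethylsilyl)phenyl trifluoromethanesulfonate | COCOc1cc(OCOC)c([Si](C)(C)C)c(OS(=O)(=O)C(F)(F)F)c1
A6 | alternative 3 | (4R)-2-acetyl-4-[(2E)-3,7-dimethylocta-2,6-dien-1-yl]-3,5-dihydroxy-4-methylcyclohexa-2,5-dien-1-one | C1=C(O)[C@@](C)(C/C=C(\C)CCC=C(C)C)C(O)=C(C(C)=O)C1=O
A7 | alternative 3 | (3R)-3-[(2E)-3,7-dimethylocta-2,6-dien-1-yl]-3-methyl-6-(2-oxopropyl)-2H-pyran-2,4(3H)-dione | CC(=O)CC1=CC(=O)[C@@](C)(C/C=C(\C)CCC=C(C)C)C(=O)O1
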